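## Analysis of the target

The numbering used throughout is: C1 carries the exocyclic methylene, C2 is the ring CH2, C3 the carbinol carbon bearing the vanillate, C4 the ring-fusion CH, C5 the quaternary carbon with the methyl group, C6 and C7 the cyclopentane CH2 groups, C8 the tertiary carbinol with the isopropyl group, C9 the ring CH2 next to C5 and C10 the allylic carbinol. The target 24 is a hydroazulene in which the cyclopentane C4–C5–C6–C7–C8 is trans-fused along C4–C5 to the cycloheptane C1–C2–C3–C4–C5–C9–C10. It has five stereocentres, 3S, 4S, 5R, 8R and 10S; C3, C4, C5 and C8 form one contiguous cluster around the fusion CH, while C10 stands apart, 1,3 to the quaternary C5. H-4, the ester oxygen on C3, the hydroxyl on C10 and the isopropyl group lie on one face, and the C5 methyl and the C8 hydroxyl on the other, so the C8 hydroxyl is cis to the C3 branch of C4 and that branch is trans to the C9 branch of C5. Sensitive groups are the tertiary alcohol (dehydration in acid), the allylic alcohol beside a 1,1-disubstituted alkene (ionisation, double-bond migration) and the aryl ester with a free phenol (cleavage or acyl shift in base). The difficulty is the crowding around C4, which is flanked by the quaternary C5 and the fully substituted C8, together with a seven-membered ring and a remote carbinol. The plan rests on one feature: if C8 is taken back to a ketone, C4 is its α-carbon, C5 its β-carbon and C3 an aldol carbinol outside the five-membered ring, which is the retron of a conjugate methyl addition to a 3-substituted cyclopentenone followed by an aldol reaction of the enolate so formed.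

## Retrosynthetic reasoning

24 is traced back to its phenol silyl ether 23. The free phenol would compete in the ester formation and is an unwelcome proton source in the organochromium step, so it stays masked until the end.

In 23 the C1–C10 bond is cut. An allylic alcohol next to an exocyclic methylene is the adduct of a 2-metalloalkene and an aldehyde, which leads to the iodoalkenyl aldehyde 21. Cutting here opens the seven-membered ring last, leaves only C10 to be set in the closure, and uses a Nozaki–Hiyama–Kishi reaction that tolerates the ester and the free tertiary alcohol.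

21 comes from acetal 20 by hydrolysis. The acyl–oxygen bond at C3 of 20 is cut to give diol 15 and the protected acid 18, itself from vanillic acid 16. Only the secondary C3 hydroxyl of 15 can be acylated, so no further protection is needed.

The C1–I bond of 15 is traced back to the terminal alkyne 13 by a Markovnikov addition of H and I that must avoid acid because of the tertiary alcohol and the acetal. 13 comes from the doubly silylated 12, so that the alkyne and the C3 hydroxyl travel in masked form through the organomagnesium steps.

In 12 the C8–isopropyl bond is cut, giving ketone 10 and isopropylmagnesium chloride 11. This is the cut that exposes the aldol retron. The forward addition has to come from the face opposite the C4 side chain so that the hydroxyl ends up cis to the C3 arm. 10 is the silyl ether of aldol 9.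

In 9 the C5–methyl bond and the C3–C4 bond are cut together, giving enone 4, methylmagnesium bromide 7 and aldehyde 6. These two bonds surround the most crowded pair of carbons, and cutting them reduces the cluster C3/C4/C5 to three achiral components. The forward step must select one face of the enone at C5, deliver the enolate with its double bond between C4 and C8, give the anti aldol, and bring the aldehyde to the face of C4 that carries the methyl group.

4 is cut at the ring–CH2 bond into vinylogous ester 1 and Grignard reagent 2 (addition and acid-induced carbonyl transposition). 6 comes from alcohol 5 by oxidation.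

## Alternatives that were turned down

Alternative 1: The bonds C3–C4 and C5–C9 are cut on a cyclopentene that already holds C8 with its hydroxyl and isopropyl group. In the forward step a stannyl radical takes bromine from the bromomethylsilyl ether A1, the silylmethyl radical adds 5-exo to C4, and the tertiary radical at C5 is captured by allyltributylstannane A2 to give the cis-fused oxasilolane A3. In its favour, the tether forces the new C3 carbon cis to the C8 oxygen and the allyl group enters anti to the new ring, so the C4/C5 and C4/C8 relationships are fixed by ring constraint. On this point it is stronger than the chosen plan, which relies on a size difference between methyl and a CH2–acetal arm. It also avoids a late addition to a hindered ketone. Against it for this target: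
- C3 emerges as a CH2–Si carbon, so after Tamao oxidation the C3 stereocentre and the C1–C2 unit still require an oxidation and a carbonyl addition whose facial control is not secured.
- Intermolecular allylation of a hindered tertiary radical competes with reduction and disproportionation.
- The allyl group has one carbon too many and needs oxidative cleavage.
- A1 requires an enantiopure tertiary cyclopentenol.
- Stoichiometric tin is used twice.

The chosen plan gives up the firm C4/C5 control but forms C3 with its oxygen, C4 and C5 and the complete C1–C3 chain in one operation, with the absolute configuration coming from a catalyst.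

Alternative 2: The C1–C10 bond is cut. In the forward step the iodoalkenyl aldehyde A4 is treated with a divalent chromium salt and catalytic divalent nickel, and the alkenylchromium species adds to the aldehyde to close the seven-membered ring, giving the silyl-protected target A5. In its favour, the step is mild, tolerates the ester and the free tertiary alcohol, and creates the allylic alcohol and the exocyclic alkene together at the very end. On the ring closure it is exactly as strong as the chosen plan, because the chosen route ends with this same closure (A4 and A5 have the structures of 21 and 23). Against it as the central idea: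
- It only moves the problem, since A4 already contains four of the five stereocentres and the closure says nothing about how the crowded cyclopentane is built.
- C10 is not secured by the mechanism.
- A large excess of chromium salt is needed.

A plan built on this step alone would have to assemble A4 stepwise; the chosen strategy supplies that assembly in one three-component step.

Alternative 3: The C4–C5 bond is traced back to a C3–C5 bond of a decalin derived from the (S)-Wieland–Miescher ketone A6. In the forward step a strong base or an aluminium Lewis acid makes C5 migrate from the carbinol carbon C3 to the mesylate-bearing C4 of hydroxy mesylate A7, giving the hydroazulenone A8 with a C3 ketone. In its favour, A6 is available in enantiopure form on scale, so the quaternary C5 is secure from the start. That is stronger than a catalytic methyl transfer to a cyclopentenone. The shift is also stereospecific and ties C4 to C5. Against it for this target: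
- A trans fusion needs the mesylate equatorial and on the face of the angular methyl. That means a cis-fused decalin with hydroxyl and mesylate on the methyl face, against the usual facial preference of additions to the Wieland–Miescher alkene, or else a later epimerisation at C4 of uncertain direction.
- A8 carries its oxygens at C3, C8 and C9, whereas the target needs C3, C8 and C10 plus a methylene on C1. The C9 oxygen must therefore be removed or shifted, and C1 and C10 functionalised on an unactivated stretch of the ring.
- The isopropyl group and the C3 configuration are still to be set.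

The step count would be far above that of the chosen route, in which every carbon arrives at the right oxidation level (C10 as an acetal, C1 as an alkyne carbon).

Key step: step 3

Assumption: which antipode of the carbene ligand leads to 5R cannot be derived reliably for this enone; both antipodes are accessible, and the route is written for the one that gives 5R.

## Route

Step 1
Reactants: 1 3-ethoxycyclopent-2-en-1-one; 2 (1,3-dioxolan-2-ylmethyl)magnesium bromide
Product: 4 3-(1,3-dioxolan-2-ylmethyl)cyclopent-2-en-1-one, via bromomagnesium alkoxide 3 (not isolated)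
Conditions: 2 (1.5 equiv), THF, 0 °C → rt; then 1 M HCl, 0 °C, 15 min
Reagents that add atoms: water, O
Why: Stork–Danheiser sequence: 1,2-addition to the vinylogous ester gives 3, and cold dilute acid hydrolyses the enol ether and eliminates water to transpose the enone. The dioxolane should survive the short cold acid contact because the vinylogous enol ether ionises far more easily.

Step 2
Reactants: 5 4-(trimethylsilyl)but-3-yn-1-ol
Product: 6 4-(trimethylsilyl)but-3-ynal
Conditions: Dess–Martin periodinane (1.2 equiv), CH2Cl2, 0 °C → rt; pentane, cold filtration through silica; used at once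
Reagents that add atoms: none
Why: Dess–Martin oxidation under non-basic conditions. The β,γ-alkynyl aldehyde can isomerise to the allenyl aldehyde, so it is not stored.

Step 3
Reactants: 4 3-(1,3-dioxolan-2-ylmethyl)cyclopent-2-en-1-one; 7 methylmagnesium bromide; 6 4-(trimethylsilyl)but-3-ynal
Product: 9 (2S,3R)-3-(1,3-dioxolan-2-ylmethyl)-2-[(1S)-1-hydroxy-4-(trimethylsilyl)but-3-yn-1-yl]-3-methylcyclopentan-1-one, via magnesium enolate 8 (not isolated)
Conditions: Cu(OTf)2 (5 mol%), chiral hydroxyalkyl N-mesitylimidazolinium hexafluorophosphate (NHC precursor, 7 mol%), 7 (1.2 equiv), Et2O, −30 °C, slow addition of 4; then 6 (1.5 equiv), −78 °C; aq. NH4Cl at −78 °C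
Reagents that add atoms: none
Why: The Grignard reagent reduces Cu(OTf)2 to monovalent copper and deprotonates the imidazolinium salt, so a chiral carbene–methylcopper species forms; it binds the enone, adds at C5 through a trivalent copper intermediate and releases the C5–methyl bond by reductive elimination, leaving bromomagnesium enolate 8 with its double bond fixed between C4 and C8. The closest known reaction type is the copper/carbene-catalysed asymmetric conjugate addition of Grignard reagents to 3-substituted cycloalkenones with aldol trapping of the magnesium enolate. No ring is closed. C5 is set by the catalyst, whose antipode decides between 5R and 5S. C3 is set by enolate geometry: the ring locks the enolate as E, and a chair Zimmerman–Traxler transition state with magnesium bridging both oxygens and the aldehyde substituent equatorial gives the anti aldol, which is 3S beside 4S. C4 is set by the substrate: the aldehyde should bind the enolate face that carries the C5 methyl, away from the larger dioxolanylmethyl arm, which puts the C3 arm trans to C9. The step needs 1,4- over 1,2-addition (copper catalysis, slow addition of 4), C–C bond formation faster than proton transfer from the α-acidic aldehyde (−78 °C, weakly basic chelated enolate, aldehyde added last) and a cold quench to prevent retro-aldol equilibration.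

Step 4
Reactants: 9 aldol adduct
Product: 10 (2S,3R)-3-(1,3-dioxolan-2-ylmethyl)-3-methyl-2-[(1S)-1-(triethylsilyloxy)-4-(trimethylsilyl)but-3-yn-1-yl]cyclopentan-1-one
Conditions: TESCl (1.5 equiv), imidazole (3 equiv), DMF, 0 °C → rt
Reagents that add atoms: chlorotriethylsilane, CC[Si](Cl)(CC)CC
Why: Silylation of the secondary alcohol with a silyl chloride and imidazole. The silyl ether blocks retro-aldol cleavage and removes the acidic OH before the organometallic addition, and the weak base should leave C4 untouched.

Step 5
Reactants: 10 silyl ether ketone; 11 isopropylmagnesium chloride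
Product: 12 (1R,2S,3R)-3-(1,3-dioxolan-2-ylmethyl)-3-methyl-1-(propan-2-yl)-2-[(1S)-1-(triethylsilyloxy)-4-(trimethylsilyl)but-3-yn-1-yl]cyclopentan-1-ol
Conditions: 11 (3 equiv), CeCl3 (3 equiv, dried), THF, −78 → 0 °C; aq. NH4Cl
Reagents that add atoms: none
Why: Organocerium addition to the ketone; the weakly basic cerium reagent suppresses enolisation toward C7 and β-hydride reduction. Attack is expected on the carbonyl face opposite the branched C4 side chain, so the hydroxyl ends up cis to the C3 arm (8R).

Step 6
Reactants: 12 tertiary alcohol
Product: 13 (1R,2S,3R)-3-(1,3-dioxolan-2-ylmethyl)-2-[(1S)-1-hydroxybut-3-yn-1-yl]-3-methyl-1-(propan-2-yl)cyclopentan-1-ol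
Conditions: Bu4NF (3 equiv), THF, 0 °C → rt
Reagents that add atoms: none
Why: Fluoride cleaves the O–Si bond of the triethylsilyl ether and the C(sp)–Si bond of the silylalkyne in one operation; acetal and tertiary alcohol are inert.

Step 7
Reactants: 13 diol alkyne
Product: 15 (1R,2S,3R)-3-(1,3-dioxolan-2-ylmethyl)-2-[(1S)-1-hydroxy-3-iodobut-3-en-1-yl]-3-methyl-1-(propan-2-yl)cyclopentan-1-ol, via tris(diisobutylaluminium) species 14 (not isolated)
Conditions: NiCl2(dppp) (5 mol%), i-Bu2AlH (3.5 equiv), THF, 0 → 22 °C; then NIS (4 equiv), 0 °C; aq. Rochelle salt
Reagents that add atoms: N-iodosuccinimide, O=C1CCC(=O)N1I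
Why: Nickel-catalysed α-selective hydroalumination of the terminal alkyne places aluminium on the internal carbon C1, and iodinolysis of the C–Al bond gives the 2-iodo-1-alkene, a net Markovnikov hydroiodination without acid. Both hydroxyl groups are masked in the flask as aluminium alkoxides, and the dioxolane should not be reduced by i-Bu2AlH in THF at room temperature.

Step 8
Reactants: 16 vanillic acid
Product: 18 4-[(tert-butyldimethylsilyl)oxy]-3-methoxybenzoic acid, via bis-silylated vanillate 17 (not isolated)
Conditions: TBSCl (2.5 equiv), imidazole (5 equiv), DMF, rt; then AcOH/THF/H2O (3:1:1), rt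
Reagents that add atoms: tert-butyldimethylsilyl chloride, CC(C)(C)[Si](C)(C)Cl
Why: Silylation of phenol and acid, then selective hydrolysis of the much more labile silyl ester; the aryl silyl ether is kept.

Step 9
Reactants: 15 iodoalkene diol; 18 protected vanillic acid
Product: 20 (1S)-1-[(1S,2R,5R)-2-(1,3-dioxolan-2-ylmethyl)-5-hydroxy-2-methyl-5-(propan-2-yl)cyclopentyl]-3-iodobut-3-en-1-yl 4-[(tert-butyldimethylsilyl)oxy]-3-methoxybenzoate, via mixed anhydride 19 (not isolated)
Conditions: 18 (1.5 equiv), 2,4,6-trichlorobenzoyl chloride (1.5 equiv), Et3N (3 equiv), THF, rt; then 15, DMAP (2 equiv), toluene, rt → 50 °C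
Reagents that add atoms: none
Why: Yamaguchi esterification: DMAP attacks the unshielded aroyl carbonyl of 19 and passes the acyl group to the secondary C3 hydroxyl, while the tertiary C8 hydroxyl is too hindered to react. C3 keeps its configuration because its C–O bond is not touched.

Step 10
Reactants: 20 acetal ester
Product: 21 (1S)-1-[(1S,2R,5R)-2-hydroxy-5-methyl-5-(2-oxoethyl)-2-(propan-2-yl)cyclopentyl]-3-iodobut-3-en-1-yl 4-[(tert-butyldimethylsilyl)oxy]-3-methoxybenzoate
Conditions: 1 M HCl/THF (1:4), rt
Reagents that add atoms: water, O
Why: Acid-catalysed acetal hydrolysis; aryl ester, aryl silyl ether and iodoalkene tolerate dilute aqueous acid at room temperature. The freed aldehyde cannot form a lactol with the C8 hydroxyl, which is trans to the C9 arm.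

Step 11
Reactants: 21 iodoalkenyl aldehyde
Product: 23 (3R,3aS,4S,7S,8aR)-3,7-dihydroxy-8a-methyl-6-methylidene-3-(propan-2-yl)decahydroazulen-4-yl 4-[(tert-butyldimethylsilyl)oxy]-3-methoxybenzoate, via alkenylchromium dichloride 22 (not isolated)
Conditions: CrCl2 (8 equiv), NiCl2 (0.1 equiv), DMSO/THF, rt, 0.005 M, slow addition of 21
Reagents that add atoms: none
Why: Nozaki–Hiyama–Kishi reaction: zerovalent nickel (from NiCl2 and CrCl2) inserts into the C–I bond, transmetalation gives the alkenyl species of trivalent chromium 22, and this adds to the aldehyde, closing the seven-membered ring by 7-exo attack on the carbonyl; the ester and the free tertiary alcohol are tolerated. In a chair-like transition state the aldehyde oxygen with its chromium should avoid the syn-axial C5 methyl, which leads to the 10S alcohol with the hydroxyl trans to that methyl.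

Step 12
Reactants: 23 silyl-protected target
Product: 24 (3R,3aS,4S,7S,8aR)-3,7-dihydroxy-8a-methyl-6-methylidene-3-(propan-2-yl)decahydroazulen-4-yl 4-hydroxy-3-methoxybenzoate
Conditions: Bu4NF/AcOH (1:1, 1.5 equiv), THF, 0 °C
Reagents that add atoms: none
Why: Fluoride cleaves the aryl silyl ether; the acetic acid buffer keeps the medium from becoming basic enough to cleave or shift the vanillate ester.

## Compound list

1 | 3-ethoxycyclopent-2-en-1-one | CCOC1=CC(=O)CC1 | starting material
2 | (1,3-dioxolan-2-ylmethyl)magnesium bromide | Br[Mg]CC1OCCO1 | starting material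
3 | bromomagnesium 1-(1,3-dioxolan-2-ylmethyl)-3-ethoxycyclopent-2-en-1-olate (racemic) | CCOC1=CC(CC2OCCO2)(O[Mg]Br)CC1 | intermediate (not isolated)
4 | 3-(1,3-dioxolan-2-ylmethyl)cyclopent-2-en-1-one | O=C1C=C(CC2OCCO2)CC1 | intermediate
5 | 4-(trimethylsilyl)but-3-yn-1-ol | C[Si](C)(C)C#CCCO | starting material
6 | 4-(trimethylsilyl)but-3-ynal | C[Si](C)(C)C#CCC=O | intermediate
7 | methylmagnesium bromide | C[Mg]Br | starting material
8 | bromomagnesium (R)-3-(1,3-dioxolan-2-ylmethyl)-3-methylcyclopent-1-en-1-olate | C[C@]1(CC2OCCO2)CCC(O[Mg]Br)=C1 | intermediate (not isolated)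
9 | (2S,3R)-3-(1,3-dioxolan-2-ylmethyl)-2-[(1S)-1-hydroxy-4-(trimethylsilyl)but-3-yn-1-yl]-3-methylcyclopentan-1-one | C[Si](C)(C)C#CC[C@H](O)[C@@H]1[C@](C)(CCC1=O)CC2OCCO2 | intermediate
10 | (2S,3R)-3-(1,3-dioxolan-2-ylmethyl)-3-methyl-2-[(1S)-1-(triethylsilyloxy)-4-(trimethylsilyl)but-3-yn-1-yl]cyclopentan-1-one | C[Si](C)(C)C#CC[C@H](O[Si](CC)(CC)CC)[C@@H]1[C@](C)(CCC1=O)CC2OCCO2 | intermediate
11 | isopropylmagnesium chloride | CC(C)[Mg]Cl | starting material
12 | (1R,2S,3R)-3-(1,3-dioxolan-2-ylmethyl)-3-methyl-1-(propan-2-yl)-2-[(1S)-1-(triethylsilyloxy)-4-(trimethylsilyl)but-3-yn-1-yl]cyclopentan-1-ol | C[Si](C)(C)C#CC[C@H](O[Si](CC)(CC)CC)[C@@H]1[C@](C)(CC[C@@]1(O)C(C)C)CC2OCCO2 | intermediate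
13 | (1R,2S,3R)-3-(1,3-dioxolan-2-ylmethyl)-2-[(1S)-1-hydroxybut-3-yn-1-yl]-3-methyl-1-(propan-2-yl)cyclopentan-1-ol | C#CC[C@H](O)[C@@H]1[C@](C)(CC[C@@]1(O)C(C)C)CC2OCCO2 | intermediate
14 | C1-(diisobutylalumino)alkene of 13 with both hydroxyls as diisobutylaluminium alkoxides | C=C([Al](CC(C)C)CC(C)C)C[C@H](O[Al](CC(C)C)CC(C)C)[C@@H]1[C@](C)(CC[C@@]1(O[Al](CC(C)C)CC(C)C)C(C)C)CC2OCCO2 | intermediate (not isolated)
15 | (1R,2S,3R)-3-(1,3-dioxolan-2-ylmethyl)-2-[(1S)-1-hydroxy-3-iodobut-3-en-1-yl]-3-methyl-1-(propan-2-yl)cyclopentan-1-ol | C=C(I)C[C@H](O)[C@@H]1[C@](C)(CC[C@@]1(O)C(C)C)CC2OCCO2 | intermediate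
16 | vanillic acid (4-hydroxy-3-methoxybenzoic acid) | COc1cc(C(=O)O)ccc1O | starting material
17 | tert-butyldimethylsilyl 4-[(tert-butyldimethylsilyl)oxy]-3-methoxybenzoate | COc1cc(C(=O)O[Si](C)(C)C(C)(C)C)ccc1O[Si](C)(C)C(C)(C)C | intermediate (not isolated)
18 | 4-[(tert-butyldimethylsilyl)oxy]-3-methoxybenzoic acid | COc1cc(C(=O)O)ccc1O[Si](C)(C)C(C)(C)C | intermediate
19 | 4-[(tert-butyldimethylsilyl)oxy]-3-methoxybenzoic 2,4,6-trichlorobenzoic anhydride | COc1cc(C(=O)OC(=O)c2c(Cl)cc(Cl)cc2Cl)ccc1O[Si](C)(C)C(C)(C)C | intermediate (not isolated)
20 | (1S)-1-[(1S,2R,5R)-2-(1,3-dioxolan-2-ylmethyl)-5-hydroxy-2-methyl-5-(propan-2-yl)cyclopentyl]-3-iodobut-3-en-1-yl 4-[(tert-butyldimethylsilyl)oxy]-3-methoxybenzoate | C=C(I)C[C@H](OC(=O)c1ccc(O[Si](C)(C)C(C)(C)C)c(OC)c1)[C@@H]2[C@](C)(CC[C@@]2(O)C(C)C)CC3OCCO3 | intermediate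
21 | (1S)-1-[(1S,2R,5R)-2-hydroxy-5-methyl-5-(2-oxoethyl)-2-(propan-2-yl)cyclopentyl]-3-iodobut-3-en-1-yl 4-[(tert-butyldimethylsilyl)oxy]-3-methoxybenzoate | C=C(I)C[C@H](OC(=O)c1ccc(O[Si](C)(C)C(C)(C)C)c(OC)c1)[C@@H]2[C@](C)(CC[C@@]2(O)C(C)C)CC=O | intermediate
22 | alkenylchromium dichloride from 21 (chromium on C1) | C=C([Cr](Cl)Cl)C[C@H](OC(=O)c1ccc(O[Si](C)(C)C(C)(C)C)c(OC)c1)[C@@H]2[C@](C)(CC[C@@]2(O)C(C)C)CC=O | intermediate (not isolated)
23 | (3R,3aS,4S,7S,8aR)-3,7-dihydroxy-8a-methyl-6-methylidene-3-(propan-2-yl)decahydroazulen-4-yl 4-[(tert-butyldimethylsilyl)oxy]-3-methoxybenzoate | C=C1C[C@H](OC(=O)c2ccc(O[Si](C)(C)C(C)(C)C)c(OC)c2)[C@@H]3[C@](C)(CC[C@@]3(O)C(C)C)C[C@@H]1O | intermediate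
24 | (3R,3aS,4S,7S,8aR)-3,7-dihydroxy-8a-methyl-6-methylidene-3-(propan-2-yl)decahydroazulen-4-yl 4-hydroxy-3-methoxybenzoate | C=C1C[C@H](OC(=O)c2ccc(O)c(OC)c2)[C@@H]2[C@](C)(CC[C@@]2(O)C(C)C)C[C@@H]1O | target

## Step count and weak points

Total step count: 12. Longest linear sequence: 10 steps (steps 1, 3, 4, 5, 6, 7, 9, 10, 11, 12, from 1 to 24); steps 2 and 8 are side branches.

Least certain steps:

Step 3 (key step). Three things can go wrong.
- Enantioface discrimination in the methyl transfer may be insufficient, because methyl is the least reactive Grignard group and a flat five-membered enone gives the chiral catalyst little to grip.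
- Facial selectivity of the aldehyde approach at C4 may be poor, because only the difference between methyl and a CH2–acetal arm separates the two enolate faces.
- Proton transfer from the α-acidic aldehyde 6 (or from the γ-position of 4) may compete with C–C bond formation and lead to allene isomerisation.

The fallback sets out from 4 and separates the two events. Conjugate addition of AlMe3 with Cu(OTf)2 and a chiral sulfonate-bearing imidazolinium salt in THF at −78 °C is a reaction type established for β-substituted cyclopentenones. The aluminium enolate is silylated in the flask with TMSOTf/Et3N to give the isolable (R)-trimethylsilyl enol ether F1, whose enantiomeric purity can be checked before the aldehyde is committed. MeLi in THF at 0 °C then cleaves the O–Si bond, MgBr2·OEt2 converts the lithium enolate into 8, and 6 is added at −78 °C, which returns to the route at 9. This detour does not change the face selectivity at C4; a C4 epimer would have to be separated at 9 or 10.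

Step 5. The ketone lies next to the fully substituted C4/C5 region, so β-hydride transfer from the isopropyl reagent (reduction) or enolisation toward C7 may compete with addition, and the C9 arm on the otherwise open face may erode facial selectivity. The fallback sets out from 10. Isopropenylmagnesium bromide with CeCl3, an sp2 nucleophile that is smaller and has no transferable β-hydrogen, gives the isopropenyl carbinol F2. Hydrogen-atom-transfer hydrogenation (Mn(dpm)3 cat., PhSiH3, t-BuOOH, i-PrOH, rt) should then reduce the 1,1-disubstituted alkene through a tertiary radical. The silyl-capped alkyne is not expected to accept a hydrogen atom, though cyclisation of that radical onto the alkyne is a possible side path. This returns to the route at 12.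

Step 7. The neighbouring aluminium alkoxide may override regiocontrol in the hydroalumination, the hydride reagent may deprotonate the alkyne, or the two alkoxides may slow the nickel catalyst. The fallback sets out from 13. Markovnikov hydrosilylation with [Cp*Ru(MeCN)3]PF6 (cat.) and Et3SiH in CH2Cl2 at 0 °C → rt tolerates free hydroxyls and gives the α-vinylsilane F3. Iododesilylation with NIS and 2,6-lutidine in (CF3)2CHOH at 0 °C then returns to the route at 15.

Step 11. Facial selectivity at the aldehyde may be insufficient, since C10 is controlled only by the conformation of the forming ring, and protonation of the alkenylchromium species may compete with a slow medium-ring closure. The fallback sets out from 21. The cyclisation mixture, containing the C10 epimer F4, is oxidised as a whole with Dess–Martin periodinane in CH2Cl2 to the enone F5. Corey–Bakshi–Shibata reduction then sets C10 under reagent control and returns to the route at 23. The (R)-configured 2-methyl oxazaborolidine with catecholborane at −78 °C is predicted to give 10S if the alkenyl carbon C1 acts as the large group; the antipodal catalyst is at hand if the neopentyl-type C9 side dominates.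

Further compounds
F1 | step 3 | (R)-{[3-(1,3-dioxolan-2-ylmethyl)-3-methylcyclopent-1-en-1-yl]oxy}trimethylsilane | C[C@]1(CC2OCCO2)CCC(O[Si](C)(C)C)=C1
F2 | step 5 | (1S,2S,3R)-3-(1,3-dioxolan-2-ylmethyl)-3-methyl-1-(prop-1-en-2-yl)-2-[(1S)-1-(triethylsilyloxy)-4-(trimethylsilyl)but-3-yn-1-yl]cyclopentan-1-ol | C[Si](C)(C)C#CC[C@H](O[Si](CC)(CC)CC)[C@@H]1[C@](C)(CC[C@@]1(O)C(C)=C)CC2OCCO2
F3 | step 7 | (1R,2S,3R)-3-(1,3-dioxolan-2-ylmethyl)-2-[(1S)-1-hydroxy-3-(triethylsilyl)but-3-en-1-yl]-3-methyl-1-(propan-2-yl)cyclopentan-1-ol | C=C([Si](CC)(CC)CC)C[C@H](O)[C@@H]1[C@](C)(CC[C@@]1(O)C(C)C)CC2OCCO2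
F4 | step 11 | C10 epimer of 23, (3R,3aS,4S,7R,8aR)-3,7-dihydroxy-8a-methyl-6-methylidene-3-(propan-2-yl)decahydroazulen-4-yl 4-[(tert-butyldimethylsilyl)oxy]-3-methoxybenzoate | C=C1C[C@H](OC(=O)c2ccc(O[Si](C)(C)C(C)(C)C)c(OC)c2)[C@@H]3[C@](C)(CC[C@@]3(O)C(C)C)C[C@H]1O
F5 | step 11 | (3R,3aS,4S,8aR)-3-hydroxy-8a-methyl-6-methylidene-7-oxo-3-(propan-2-yl)decahydroazulen-4-yl 4-[(tert-butyldimethylsilyl)oxy]-3-methoxybenzoate | C=C1C[C@H](OC(=O)c2ccc(O[Si](C)(C)C(C)(C)C)c(OC)c2)[C@@H]3[C@](C)(CC[C@@]3(O)C(C)C)CC1=O
A1 | alternative 1 | (bromomethyl)dimethyl{[(1R)-3-methyl-1-(propan-2-yl)cyclopent-2-en-1-yl]oxy}silane | BrC[Si](C)(C)O[C@@]1(C(C)C)CCC(C)=C1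
A2 | alternative 1 | allyltributylstannane | C=CC[Sn](CCCC)(CCCC)CCCC
A3 | alternative 1 | cis-fused oxasilolane with allyl-bearing quaternary C5 | C=CC[C@@]1(C)CC[C@]2(C(C)C)O[Si](C)(C)C[C@H]12
A4 | alternative 2 | iodoalkenyl aldehyde (same structure as 21) | C=C(I)C[C@H](OC(=O)c1ccc(O[Si](C)(C)C(C)(C)C)c(OC)c1)[C@@H]2[C@](C)(CC[C@@]2(O)C(C)C)CC=O
A5 | alternative 2 | silyl-protected target (same structure as 23) | C=C1C[C@H](OC(=O)c2ccc(O[Si](C)(C)C(C)(C)C)c(OC)c2)[C@@H]3[C@](C)(CC[C@@]3(O)C(C)C)C[C@@H]1O
A6 | alternative 3 | (S)-Wieland–Miescher ketone | C[C@]12CCC(=O)C=C1CCCC2=O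
A7 | alternative 3 | cis-fused decalin hydroxy mesylate (angular methyl, tertiary hydroxyl, mesylate and silyl ether on one face; dioxolane at C9) | O[C@]12CCCC3(OCCO3)[C@@]1(C)CC[C@H](O[Si](C)(C)C(C)(C)C)[C@@H]2OS(C)(=O)=O
A8 | alternative 3 | trans-fused hydroazulenone with C3 ketone, C8 silyl ether and C9 dioxolane | C1CC(=O)[C@@H]2[C@](C)(CC[C@@H]2O[Si](C)(C)C(C)(C)C)C3(OCCO3)C1
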